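**Retrosynthetic overview**

1. Numbering: C1 (methyl-bearing fusion carbon), C2, C3, C4 (isopropyl carbinol), C5 (fusion CH), C6 (aroyloxy carbon), C7=C8 (methyl on C8), C9 (acetoxy carbon), C10. Ring A is the seven-membered ring (C1, C5–C10), ring B the five-membered ring (C1–C5), and β is the face of the C1 methyl. The strategy rests on the adjacent fusion stereocentres C1 and C5 lying β and α to the oxygenated C6: with C6 as the carbonyl of a 3-methylcyclohept-2-enone, C1 is the acceptor carbon (takes C2) and C5 the enolate carbon (takes C4).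
2. Late disconnections: phenol silyl ether, C6 ester, hydroxyl-directed reduction of the C6 ketone from the 4β-OH, C9 acetate, C9 oxygen by vinylogous Rubottom oxidation of the 8-methyl enone, C8 methyl and C7=C8 by conjugate addition and Saegusa oxidation.
3. Ring B: C3–C4 bond by SmI2 Barbier closure of a C3 iodide onto the C4 isopropyl ketone, with C6 held as a silyl ether so that C4 is the only carbonyl.
4. Ring A is purchased; C1–C2 and C4–C5 come from one copper-catalysed enantioselective vinylation–aldol of 3-methylcyclohept-2-en-1-one with a silylvinyl alane and isobutyraldehyde. Ring order: A (bought), then B (step 9).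

Key step: step 2

Assumption: the carbinol centres formed at C4 (step 2) and C6 (step 4) are carried as epimer mixtures and left undefined in the SMILES, because both carbons are oxidised to ketones later (steps 8 and 11).

**Route**

Step 1
Reactants: 1 ethynyltrimethylsilane; 2 diisobutylaluminium hydride
Product: 3 diisobutyl[1-(trimethylsilyl)ethenyl]aluminium
Conditions: hexanes/THF (5:1), 55 °C, 2 h; used as a stock solution
Reagents that add atoms: none
Why: Alkyne hydroalumination places aluminium on the silicon-bearing carbon, where the C–Al bond is stabilised by silicon, and the donor solvent suppresses deprotonation of the terminal alkyne.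

Step 2
Reactants: 3 diisobutyl[1-(trimethylsilyl)ethenyl]aluminium; 4 3-methylcyclohept-2-en-1-one; 5 isobutyraldehyde
Product: 7 (2R,3R)-2-(1-hydroxy-2-methylpropyl)-3-methyl-3-[1-(trimethylsilyl)ethenyl]cycloheptan-1-one, via aluminium enolate 6 (not isolated)
Conditions: Cu(OTf)2 (5 mol %), chiral sulfonate-bearing imidazolinium salt (carbene precursor, 5 mol %), 3 (1.5 equiv), THF, −78 °C; then 5 (3 equiv), −78 → −30 °C; aq. Rochelle salt
Reagents that add atoms: none
Why: Enantioselective conjugate addition followed by aluminium-enolate aldol addition: Cu(OTf)2 is reduced by the alane to carbene-bound monovalent copper, the silylvinyl group passes from aluminium to copper, the vinylcopper binds the enone, adds at the β-carbon C1 through a trivalent-copper intermediate and reductive elimination, and the diisobutylaluminium enolate 6 then adds to isobutyraldehyde through a closed six-membered transition state. The closest known reaction type is the carbene–copper-catalysed addition of silyl-substituted vinylaluminium reagents to β-substituted cyclic enones of ring size five to seven with electrophilic capture of the aluminium enolate. No ring is closed; the C1–C2 and C4–C5 bonds are formed. C1 is set by the chiral carbene ligand, whose enantiomer is chosen to give the (R) quaternary centre, and C5 is set by the substrate, the aldehyde approaching the enolate face anti to the bulky silylvinyl group so that C2 and C4 end up trans on ring A; the carbinol centre C4 is not controlled and is oxidised later. The step needs 1,4- over 1,2-addition and vinyl over isobutyl transfer, which copper catalysis and the readier transfer of the sp2 ligand secure, and aldol addition only at C5, which follows because the enolate is generated regiospecifically at C5–C6 and the aldehyde is added after the enone is consumed.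

Step 3
Reactants: 7 (2R,3R)-2-(1-hydroxy-2-methylpropyl)-3-methyl-3-[1-(trimethylsilyl)ethenyl]cycloheptan-1-one
Product: 8 (2R,3S)-3-ethenyl-2-(1-hydroxy-2-methylpropyl)-3-methylcycloheptan-1-one
Conditions: CF3CO2H (5 equiv), CHCl3, 0 → 22 °C; aq. NaHCO3
Reagents that add atoms: none
Why: Protodesilylation of the vinylsilane by ipso protonation to a β-silyl-stabilised cation and loss of silicon to trifluoroacetate leaves the vinyl group, while the ketone and the secondary alcohol should tolerate the acid at this temperature.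

Step 4
Reactants: 8 (2R,3S)-3-ethenyl-2-(1-hydroxy-2-methylpropyl)-3-methylcycloheptan-1-one
Product: 9 3-ethenyl-2-(1-hydroxy-2-methylpropyl)-3-methylcycloheptan-1-ol (C1 and C5 as in 8; epimers at C4 and C6)
Conditions: NaBH4, MeOH, 0 °C → rt
Reagents that add atoms: none
Why: Borohydride reduction takes C6 to the alcohol level so that it cannot compete with C4 as an electrophile in the ring closure; the new centre is re-oxidised in step 11 and need not be controlled.

Step 5
Reactants: 9 3-ethenyl-2-(1-hydroxy-2-methylpropyl)-3-methylcycloheptan-1-ol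
Product: 10 1-[7-(tert-butyldimethylsilyloxy)-2-ethenyl-2-methylcycloheptyl]-2-methylpropan-1-ol (C6 silyl ether, free C4 hydroxyl)
Conditions: TBSCl (1.1 equiv), imidazole, DMF, 0 °C
Reagents that add atoms: tert-butyldimethylsilyl chloride, CC(C)(C)[Si](C)(C)Cl
Why: Sterically selective silylation should occur at O6, which has the ring CH2 C7 as a neighbour, rather than at O4, which is flanked by the isopropyl group and the fully branched C5.

Step 6
Reactants: 10 1-[7-(tert-butyldimethylsilyloxy)-2-ethenyl-2-methylcycloheptyl]-2-methylpropan-1-ol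
Product: 11 1-[7-(tert-butyldimethylsilyloxy)-2-(2-hydroxyethyl)-2-methylcycloheptyl]-2-methylpropan-1-ol
Conditions: 9-BBN (3 equiv), THF, 0 → 50 °C; then NaOH, H2O2, 0 °C
Reagents that add atoms: hydrogen peroxide, OO
Why: Hydroboration–oxidation with the bulky dialkylborane puts boron on the terminal carbon C3 of the monosubstituted alkene and alkaline peroxide replaces it by hydroxyl.

Step 7
Reactants: 11 1-[7-(tert-butyldimethylsilyloxy)-2-(2-hydroxyethyl)-2-methylcycloheptyl]-2-methylpropan-1-ol
Product: 12 1-[7-(tert-butyldimethylsilyloxy)-2-(2-iodoethyl)-2-methylcycloheptyl]-2-methylpropan-1-ol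
Conditions: I2, PPh3, imidazole, CH2Cl2, 0 °C
Reagents that add atoms: iodine, II
Why: Appel-type iodination activates only the primary hydroxyl as its alkoxyphosphonium ion, which iodide displaces by SN2, the shielded secondary C4 hydroxyl being left alone.

Step 8
Reactants: 12 1-[7-(tert-butyldimethylsilyloxy)-2-(2-iodoethyl)-2-methylcycloheptyl]-2-methylpropan-1-ol
Product: 13 1-[7-(tert-butyldimethylsilyloxy)-2-(2-iodoethyl)-2-methylcycloheptyl]-2-methylpropan-1-one
Conditions: Dess–Martin periodinane, NaHCO3, CH2Cl2, 0 °C → rt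
Reagents that add atoms: none
Why: Dess–Martin oxidation converts the hindered C4 carbinol to the isopropyl ketone under buffered neutral conditions that should spare the alkyl iodide, the silyl ether and the C5 configuration.

Step 9
Reactants: 13 1-[7-(tert-butyldimethylsilyloxy)-2-(2-iodoethyl)-2-methylcycloheptyl]-2-methylpropan-1-one
Product: 14 6-(tert-butyldimethylsilyloxy)-4α-isopropyl-1β-methyl-5αH-perhydroazulen-4β-ol (trans-fused; C6 epimers)
Conditions: SmI2 (2.5 equiv), HMPA, THF, −78 → 0 °C; aq. NH4Cl
Reagents that add atoms: none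
Why: Samarium Barbier cyclisation: reduction of the C–I bond gives a C3 organosamarium that adds 5-exo to the C4 ketone, closing ring B trans-fused because C2 and C4 are trans on ring A, and the carbonyl should react through the rotamer with the isopropyl group beside H5 and away from C6, which places the new hydroxyl on the β face.

Step 10
Reactants: 14 6-(tert-butyldimethylsilyloxy)-4α-isopropyl-1β-methyl-5αH-perhydroazulen-4β-ol
Product: 15 4α-isopropyl-1β-methyl-5αH-perhydroazulene-4β,6-diol
Conditions: TBAF, THF, 50 °C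
Reagents that add atoms: none
Why: Fluoride desilylation frees the C6 hydroxyl, and since no carbonyl is present the basic fluoride cannot trigger a retro-aldol cleavage.

Step 11
Reactants: 15 4α-isopropyl-1β-methyl-5αH-perhydroazulene-4β,6-diol
Product: 16 4β-hydroxy-4α-isopropyl-1β-methyl-5αH-perhydroazulen-6-one
Conditions: Dess–Martin periodinane, NaHCO3, CH2Cl2, 0 °C
Reagents that add atoms: none
Why: Dess–Martin oxidation can only touch the secondary C6 alcohol, the tertiary C4 alcohol being unoxidisable, and the buffered medium should avoid retro-aldol cleavage and epimerisation at C5.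

Step 12
Reactants: 16 4β-hydroxy-4α-isopropyl-1β-methyl-5αH-perhydroazulen-6-one
Product: 17 4α-isopropyl-1β-methyl-4β,6-bis(trimethylsilyloxy)-5αH-hydroazul-6-ene (C6=C7 silyl enol ether)
Conditions: TMSOTf (3 equiv), Et3N, CH2Cl2, 0 °C
Reagents that add atoms: trimethylsilyl trifluoromethanesulfonate, C[Si](C)(C)OS(=O)(=O)C(F)(F)F
Why: Soft enolisation with silyl triflate and amine caps the tertiary alcohol and forms the silyl enol ether toward C7, because H5 is buried between two fully substituted carbons and enolisation there would give a strained tetrasubstituted alkene.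

Step 13
Reactants: 17 4α-isopropyl-1β-methyl-4β,6-bis(trimethylsilyloxy)-5αH-hydroazul-6-ene
Product: 18 4α-isopropyl-1β-methyl-4β-(trimethylsilyloxy)-5αH-hydroazul-7-en-6-one
Conditions: Pd(OAc)2 (1.1 equiv), MeCN, rt
Reagents that add atoms: none
Why: Saegusa–Ito oxidation by palladation at C7 and β-hydride elimination of H8 gives the C7=C8 enone, the only dehydrogenation possible since C4 and C1 carry no hydrogen.

Step 14
Reactants: 18 4α-isopropyl-1β-methyl-4β-(trimethylsilyloxy)-5αH-hydroazul-7-en-6-one
Product: 19 4α-isopropyl-1β,8-dimethyl-4β,6-bis(trimethylsilyloxy)-5αH-hydroazul-6-ene (C8 epimers)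
Conditions: MeMgBr, CuBr·SMe2 (10 mol %), TMSCl, HMPA, THF, −78 °C; Et3N
Reagents that add atoms: methylmagnesium bromide, C[Mg]Br; chlorotrimethylsilane, C[Si](C)(C)Cl
Why: Copper-catalysed conjugate addition of the Grignard reagent with silyl chloride trapping puts the methyl group on the unhindered β-carbon C8 and delivers the C6–C7 silyl enol ether, the C8 configuration being irrelevant because C8 becomes sp2 in the next step.

Step 15
Reactants: 19 4α-isopropyl-1β,8-dimethyl-4β,6-bis(trimethylsilyloxy)-5αH-hydroazul-6-ene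
Product: 20 4α-isopropyl-1β,8-dimethyl-4β-(trimethylsilyloxy)-5αH-hydroazul-7-en-6-one
Conditions: Pd(OAc)2 (1.1 equiv), MeCN, rt
Reagents that add atoms: none
Why: A second Saegusa–Ito oxidation, by palladation at C7 and β-hydride elimination of the remaining H8, restores the enone with the methyl group now on C8.

Step 16
Reactants: 20 4α-isopropyl-1β,8-dimethyl-4β-(trimethylsilyloxy)-5αH-hydroazul-7-en-6-one
Product: 21 6-(tert-butyldimethylsilyloxy)-4α-isopropyl-1β,8-dimethyl-4β-(trimethylsilyloxy)-5αH-hydroazula-6,8-diene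
Conditions: TBSOTf, Et3N, CH2Cl2, 0 °C → rt
Reagents that add atoms: tert-butyldimethylsilyl trifluoromethanesulfonate, CC(C)(C)[Si](C)(C)OS(=O)(=O)C(F)(F)F
Why: Vinylogous enolisation by O-silylation and loss of a γ-proton from the ring CH2 C9 should give the through-conjugated endocyclic dienol ether, favoured as the more substituted diene over the exocyclic isomer from the C8 methyl and over α′-enolisation at the shielded C5.

Step 17
Reactants: 21 6-(tert-butyldimethylsilyloxy)-4α-isopropyl-1β,8-dimethyl-4β-(trimethylsilyloxy)-5αH-hydroazula-6,8-diene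
Product: 23 4β,9α-dihydroxy-4α-isopropyl-1β,8-dimethyl-5αH-hydroazul-7-en-6-one, via 9α-silyloxy enone 22 (not isolated)
Conditions: mCPBA, NaHCO3, CH2Cl2, −20 °C; then HF·pyridine, THF/pyridine, 0 °C
Reagents that add atoms: 3-chloroperoxybenzoic acid, OOC(=O)c1cccc(Cl)c1
Why: Vinylogous Rubottom oxidation: the peracid should epoxidise the electron-rich distal C8=C9 bond from the α face, anti to the axial C1 methyl, the epoxide opens with silyl transfer to the 9α-silyloxy enone, and fluoride then removes both silyl groups.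

Step 18
Reactants: 23 4β,9α-dihydroxy-4α-isopropyl-1β,8-dimethyl-5αH-hydroazul-7-en-6-one
Product: 24 9α-acetoxy-4β-hydroxy-4α-isopropyl-1β,8-dimethyl-5αH-hydroazul-7-en-6-one
Conditions: Ac2O, pyridine, DMAP (cat.), CH2Cl2, 0 °C
Reagents that add atoms: acetic anhydride, CC(=O)OC(C)=O
Why: DMAP-catalysed acetylation occurs only at the secondary allylic C9 hydroxyl, the hindered tertiary C4 hydroxyl being inert under these conditions.

Step 19
Reactants: 24 9α-acetoxy-4β-hydroxy-4α-isopropyl-1β,8-dimethyl-5αH-hydroazul-7-en-6-one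
Product: 25 9α-acetoxy-4α-isopropyl-1β,8-dimethyl-5αH-hydroazul-7-ene-4β,6α-diol
Conditions: Me4NBH(OAc)3, MeCN/AcOH (1:1), −30 °C
Reagents that add atoms: none
Why: Hydroxyl-directed Evans–Saksena reduction: the 4β-hydroxyl exchanges onto boron and delivers hydride through a chair-like six-membered transition state to the β face of the C6 carbonyl, which should give the 6α-alcohol (1,3-anti to O4) by 1,2-reduction without touching the acetate.

Step 20
Reactants: 25 9α-acetoxy-4α-isopropyl-1β,8-dimethyl-5αH-hydroazul-7-ene-4β,6α-diol; 26 4-[(tert-butyldimethylsilyl)oxy]benzoic acid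
Product: 27 9α-acetoxy-6α-[4-(tert-butyldimethylsilyloxy)benzoyloxy]-4α-isopropyl-1β,8-dimethyl-5αH-hydroazul-7-en-4β-ol
Conditions: EDC·HCl, DMAP, CH2Cl2, rt
Reagents that add atoms: none
Why: Steglich esterification acylates the only secondary hydroxyl (C6), the tertiary C4 hydroxyl does not react, and the silyl ether keeps the phenol from self-condensation.

Step 21
Reactants: 27 9α-acetoxy-6α-[4-(tert-butyldimethylsilyloxy)benzoyloxy]-4α-isopropyl-1β,8-dimethyl-5αH-hydroazul-7-en-4β-ol
Product: 28 9α-acetoxy-6α-(4-hydroxybenzoyloxy)-4α-isopropyl-1β,8-dimethyl-5αH-hydroazul-7-en-4β-ol (CNP0305796.2)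
Conditions: KHF2, MeOH, rt
Reagents that add atoms: none
Why: Fluoride cleavage of the aryl silyl ether, which is far more labile toward bifluoride than the alkyl esters, should release the phenol without transesterifying the acetate or the benzoate.

**Compound list**

1 | ethynyltrimethylsilane | C#C[Si](C)(C)C | starting material
2 | diisobutylaluminium hydride | CC(C)C[AlH]CC(C)C | starting material
3 | diisobutyl[1-(trimethylsilyl)ethenyl]aluminium | C=C([Si](C)(C)C)[Al](CC(C)C)CC(C)C | intermediate
4 | 3-methylcyclohept-2-en-1-one | CC1=CC(=O)CCCC1 | starting material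
5 | isobutyraldehyde | CC(C)C=O | starting material
6 | diisobutylaluminium enolate of (R)-3-methyl-3-[1-(trimethylsilyl)ethenyl]cycloheptanone (C5=C6 enolate) | C=C([Si](C)(C)C)[C@]1(C)CCCCC(O[Al](CC(C)C)CC(C)C)=C1 | intermediate (not isolated)
7 | (2R,3R)-2-(1-hydroxy-2-methylpropyl)-3-methyl-3-[1-(trimethylsilyl)ethenyl]cycloheptan-1-one | C=C([Si](C)(C)C)[C@]1(C)CCCCC(=O)[C@H]1C(O)C(C)C | intermediate
8 | (2R,3S)-3-ethenyl-2-(1-hydroxy-2-methylpropyl)-3-methylcycloheptan-1-one | C=C[C@]1(C)CCCCC(=O)[C@H]1C(O)C(C)C | intermediate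
9 | 3-ethenyl-2-(1-hydroxy-2-methylpropyl)-3-methylcycloheptan-1-ol | C=C[C@]1(C)CCCCC(O)[C@H]1C(O)C(C)C | intermediate
10 | 1-[7-(tert-butyldimethylsilyloxy)-2-ethenyl-2-methylcycloheptyl]-2-methylpropan-1-ol | C=C[C@]1(C)CCCCC(O[Si](C)(C)C(C)(C)C)[C@H]1C(O)C(C)C | intermediate
11 | 1-[7-(tert-butyldimethylsilyloxy)-2-(2-hydroxyethyl)-2-methylcycloheptyl]-2-methylpropan-1-ol | OCC[C@]1(C)CCCCC(O[Si](C)(C)C(C)(C)C)[C@H]1C(O)C(C)C | intermediate
12 | 1-[7-(tert-butyldimethylsilyloxy)-2-(2-iodoethyl)-2-methylcycloheptyl]-2-methylpropan-1-ol | ICC[C@]1(C)CCCCC(O[Si](C)(C)C(C)(C)C)[C@H]1C(O)C(C)C | intermediate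
13 | 1-[7-(tert-butyldimethylsilyloxy)-2-(2-iodoethyl)-2-methylcycloheptyl]-2-methylpropan-1-one | ICC[C@]1(C)CCCCC(O[Si](C)(C)C(C)(C)C)[C@H]1C(=O)C(C)C | intermediate
14 | 6-(tert-butyldimethylsilyloxy)-4α-isopropyl-1β-methyl-5αH-perhydroazulen-4β-ol | C1C[C@@]2(C)CC[C@@](O)(C(C)C)[C@@H]2C(O[Si](C)(C)C(C)(C)C)CC1 | intermediate
15 | 4α-isopropyl-1β-methyl-5αH-perhydroazulene-4β,6-diol | C1C[C@@]2(C)CC[C@@](O)(C(C)C)[C@@H]2C(O)CC1 | intermediate
16 | 4β-hydroxy-4α-isopropyl-1β-methyl-5αH-perhydroazulen-6-one | C1C[C@@]2(C)CC[C@@](O)(C(C)C)[C@@H]2C(=O)CC1 | intermediate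
17 | 4α-isopropyl-1β-methyl-4β,6-bis(trimethylsilyloxy)-5αH-hydroazul-6-ene | C1C[C@@]2(C)CC[C@@](O[Si](C)(C)C)(C(C)C)[C@@H]2C(O[Si](C)(C)C)=CC1 | intermediate
18 | 4α-isopropyl-1β-methyl-4β-(trimethylsilyloxy)-5αH-hydroazul-7-en-6-one | C1C[C@@]2(C)CC[C@@](O[Si](C)(C)C)(C(C)C)[C@@H]2C(=O)C=C1 | intermediate
19 | 4α-isopropyl-1β,8-dimethyl-4β,6-bis(trimethylsilyloxy)-5αH-hydroazul-6-ene | C1C[C@@]2(C)CC[C@@](O[Si](C)(C)C)(C(C)C)[C@@H]2C(O[Si](C)(C)C)=CC1C | intermediate
20 | 4α-isopropyl-1β,8-dimethyl-4β-(trimethylsilyloxy)-5αH-hydroazul-7-en-6-one | C1C[C@@]2(C)CC[C@@](O[Si](C)(C)C)(C(C)C)[C@@H]2C(=O)C=C1C | intermediate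
21 | 6-(tert-butyldimethylsilyloxy)-4α-isopropyl-1β,8-dimethyl-4β-(trimethylsilyloxy)-5αH-hydroazula-6,8-diene | CC1=CC[C@@]2(C)CC[C@@](O[Si](C)(C)C)(C(C)C)[C@@H]2C(O[Si](C)(C)C(C)(C)C)=C1 | intermediate
22 | 9α-(tert-butyldimethylsilyloxy)-4α-isopropyl-1β,8-dimethyl-4β-(trimethylsilyloxy)-5αH-hydroazul-7-en-6-one | CC(C)(C)[Si](C)(C)O[C@H]1C[C@@]2(C)CC[C@@](O[Si](C)(C)C)(C(C)C)[C@@H]2C(=O)C=C1C | intermediate (not isolated)
23 | 4β,9α-dihydroxy-4α-isopropyl-1β,8-dimethyl-5αH-hydroazul-7-en-6-one | O[C@H]1C[C@@]2(C)CC[C@@](O)(C(C)C)[C@@H]2C(=O)C=C1C | intermediate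
24 | 9α-acetoxy-4β-hydroxy-4α-isopropyl-1β,8-dimethyl-5αH-hydroazul-7-en-6-one | CC(=O)O[C@H]1C[C@@]2(C)CC[C@@](O)(C(C)C)[C@@H]2C(=O)C=C1C | intermediate
25 | 9α-acetoxy-4α-isopropyl-1β,8-dimethyl-5αH-hydroazul-7-ene-4β,6α-diol | CC(=O)O[C@H]1C[C@@]2(C)CC[C@@](O)(C(C)C)[C@@H]2[C@@H](O)C=C1C | intermediate
26 | 4-[(tert-butyldimethylsilyl)oxy]benzoic acid | CC(C)(C)[Si](C)(C)Oc1ccc(cc1)C(=O)O | starting material
27 | 9α-acetoxy-6α-[4-(tert-butyldimethylsilyloxy)benzoyloxy]-4α-isopropyl-1β,8-dimethyl-5αH-hydroazul-7-en-4β-ol | CC(=O)O[C@H]1C[C@@]2(C)CC[C@@](O)(C(C)C)[C@@H]2[C@@H](OC(=O)c2ccc(O[Si](C)(C)C(C)(C)C)cc2)C=C1C | intermediate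
28 | 9α-acetoxy-6α-(4-hydroxybenzoyloxy)-4α-isopropyl-1β,8-dimethyl-5αH-hydroazul-7-en-4β-ol (CNP0305796.2) | CC(=O)O[C@H]1C[C@@]2(C)CC[C@@](O)(C(C)C)[C@@H]2[C@@H](OC(=O)c2ccc(O)cc2)C=C1C | target

**Step count**

Total steps: 21. Longest linear sequence: 21 steps (1/2 → 28); acid 26 is purchased.

**Steps most likely to fail**

Step 2. Capture of the congested aluminium enolate by the aldehyde may stay incomplete, so that the simple conjugate adduct is returned on work-up, or isobutyl and hydride transfer from aluminium may consume the aldehyde. Fallback: starting again from enone 4 and alane 3, the conjugate addition is run as before and enolate 6 is silylated with Et3SiOTf to give the isolable triethylsilyl enol ether F1. A Mukaiyama aldol addition of F1 to aldehyde 5 (BF3·OEt2, CH2Cl2, −78 °C), a Lewis-acid process with an open transition state that no longer depends on the nucleophilicity of the aluminium enolate, should then give 7, where the route is rejoined.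

Step 9. The C3 organosamarium may be protonated before it adds, for instance after enolisation of the hindered C4 ketone, so that iodine is lost without ring closure, or the ketone may be reduced first. Fallback: from iodo ketone 13, displacement with PhSO2Na (DMF, rt) gives the phenyl sulfone F2. Deprotonation next to sulfur (LDA, THF, −78 °C) and intramolecular addition of the stabilised carbanion to the C4 ketone close ring B as the β-hydroxy sulfone F3, under the same rotamer control, and reductive desulfonylation (Mg, MeOH) returns the route at 14.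

Step 17 (together with the dienol ether of step 16). Enolisation may run toward the C8 methyl instead of C9, the peracid may attack the enol-ether double bond and deliver oxygen to C7, or attack may occur on the β face. Fallback: from enone 20 the order is changed so that C9 is oxidised by an allylic ene process whose position is fixed by the alkene substitution pattern. HF·pyridine frees the tertiary alcohol to give the hydroxy enone F4, Me4NBH(OAc)3 gives the 4β,6α-diol F5, and Steglich esterification with 26 gives the C6 ester F6. SeO2 (cat.)/t-BuOOH should then oxidise the ring CH2 at the more substituted alkene terminus to the 9β-alcohol F7, selenium engaging C7 anti to the 6α-ester and oxygen arriving on the same face at C9. Mitsunobu esterification with acetic acid (PPh3, DIAD) inverts C9 and gives the 9α-acetate 27, where the route is rejoined.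

**Further compounds**

F1 | step 2 | triethylsilyl enol ether of (R)-3-methyl-3-[1-(trimethylsilyl)ethenyl]cycloheptanone (C5=C6) | C=C([Si](C)(C)C)[C@]1(C)CCCCC(O[Si](CC)(CC)CC)=C1
F2 | step 9 | 1-[7-(tert-butyldimethylsilyloxy)-2-methyl-2-[2-(phenylsulfonyl)ethyl]cycloheptyl]-2-methylpropan-1-one | O=S(=O)(CC[C@]1(C)CCCCC(O[Si](C)(C)C(C)(C)C)[C@H]1C(=O)C(C)C)c1ccccc1
F3 | step 9 | 6-(tert-butyldimethylsilyloxy)-4α-isopropyl-1β-methyl-3-(phenylsulfonyl)-5αH-perhydroazulen-4β-ol | C1C[C@@]2(C)CC(S(=O)(=O)c3ccccc3)[C@@](O)(C(C)C)[C@@H]2C(O[Si](C)(C)C(C)(C)C)CC1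
F4 | step 17 | 4β-hydroxy-4α-isopropyl-1β,8-dimethyl-5αH-hydroazul-7-en-6-one | C1C[C@@]2(C)CC[C@@](O)(C(C)C)[C@@H]2C(=O)C=C1C
F5 | step 17 | 4α-isopropyl-1β,8-dimethyl-5αH-hydroazul-7-ene-4β,6α-diol | C1C[C@@]2(C)CC[C@@](O)(C(C)C)[C@@H]2[C@@H](O)C=C1C
F6 | step 17 | 6α-[4-(tert-butyldimethylsilyloxy)benzoyloxy]-4α-isopropyl-1β,8-dimethyl-5αH-hydroazul-7-en-4β-ol | C1C[C@@]2(C)CC[C@@](O)(C(C)C)[C@@H]2[C@@H](OC(=O)c2ccc(O[Si](C)(C)C(C)(C)C)cc2)C=C1C
F7 | step 17 | 6α-[4-(tert-butyldimethylsilyloxy)benzoyloxy]-4α-isopropyl-1β,8-dimethyl-5αH-hydroazul-7-ene-4β,9β-diol | O[C@@H]1C[C@@]2(C)CC[C@@](O)(C(C)C)[C@@H]2[C@@H](OC(=O)c2ccc(O[Si](C)(C)C(C)(C)C)cc2)C=C1C
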